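**Retrosynthetic overview**

- The strategy rests on ring A: three contiguous oxygens (C6 OMe, C7 OH, C8 OMe) beside an unsubstituted C5 are the imprint of a 1,2,3-trioxygenated butadiene. Ring A is therefore made de novo by [4+2] benzannulation across C4a–C8a of a chiral ring B enone (bonds C5–C4a and C8–C8a).
- Ring B first: an auxiliary-controlled Diels–Alder reaction of butadiene with a dimenthyl fumarate sets C2 and C3. Reduction, acetylation and a non-transposing allylic oxidation give trans-5,6-bis(acetoxymethyl)cyclohex-2-enone; the oxygen must end on a former allylic CH2, since a transposing oxidation would give the 4,5-disubstituted enone.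
- Ring A second: the 2-benzyloxy ketene-acetal diene (from methyl acetoacetate) adds to the enone; loss of methanol and silanol, then DDQ, gives the 8-hydroxy-1-tetralone with C6 OMe, C7 OBn and C8 OH already distinguished.
- Pendant aryl last: C8 O-methylation, C1 reduction, Friedel–Crafts capture of the C1 cation by 2,6-dimethoxyphenol trans to C2 (sets C1), then deacetylation and debenzylation.

Key step: step 11

Remark on numbering: all bicyclic compounds use tetralin (lignan) numbering: C1 aryl-bearing carbon, C2 and C3 the CH2O-bearing carbons, C4 the benzylic CH2, C4a–C8a ring A.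

Assumption on the auxiliary: the Et2AlCl-promoted addition to a dimenthyl fumarate is taken to occur on the alkene face remote from the isopropyl-bearing ring carbon of both s-trans menthyl esters. For the (1S,2R,5S)-menthyl ester this leads to the (1R,2R)-diester needed here. Should the adduct prove to be (1S,2S), the (1R,2S,5R)-menthyl ester is used instead, with no other change.

**Route**

Step 1
Reactants: 1 fumaric acid; 2 (1S,2R,5S)-menthol (2.2 equiv in all, one per carboxyl group)
Product: 3 di[(1S,2R,5S)-menthyl] fumarate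
Conditions: p-TsOH·H2O (5 mol%), toluene, reflux, Dean–Stark
Reagents that add atoms: (1S,2R,5S)-menthol (the second equivalent of 2, for the second carboxyl group), CC(C)[C@H]1CC[C@H](C)C[C@@H]1O
Why: twofold Fischer esterification, each carboxyl group of the diacid taking up one molecule of menthol, driven by azeotropic removal of water; no stereocentre is touched.

Step 2
Reactants: 3 di[(1S,2R,5S)-menthyl] fumarate; 4 buta-1,3-diene
Product: 5 di[(1S,2R,5S)-menthyl] (1R,2R)-cyclohex-4-ene-1,2-dicarboxylate
Conditions: 4 (excess), Et2AlCl (1.1 equiv), toluene, −40 °C; aq. HCl work-up; recrystallisation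
Reagents that add atoms: none
Why: Lewis-acid-promoted, auxiliary-controlled Diels–Alder reaction in which both s-trans menthyl esters shield the same alkene face, so the diene adds to the open face and sets both ring stereocentres (later C2 and C3) as R,R, with crystallisation expected to remove the minor diastereomer.

Step 3
Reactants: 5 di[(1S,2R,5S)-menthyl] (1R,2R)-cyclohex-4-ene-1,2-dicarboxylate
Product: 6 (1R,2R)-cyclohex-4-ene-1,2-dimethanol
Conditions: LiAlH4, THF, 0 °C → reflux; Fieser work-up
Reagents that add atoms: none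
Why: hydride reduction of both esters to primary alcohols without epimerisation of the adjacent centres, the alkene being inert and the menthol recoverable.

Step 4
Reactants: 6 (1R,2R)-cyclohex-4-ene-1,2-dimethanol
Product: 7 (4R,5R)-4,5-bis(acetoxymethyl)cyclohexene
Conditions: Ac2O, pyridine, DMAP (cat.), CH2Cl2, rt
Reagents that add atoms: acetic anhydride, CC(=O)OC(C)=O
Why: DMAP-catalysed acylation of two unhindered primary alcohols; the acetates later assist the C1 arylation and come off under mild methanolysis.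

Step 5
Reactants: 7 (4R,5R)-4,5-bis(acetoxymethyl)cyclohexene
Product: 8 (5R,6R)-5,6-bis(acetoxymethyl)cyclohex-2-en-1-ol (C1 epimers)
Conditions: SeO2 (0.5 equiv), t-BuOOH (3 equiv), CH2Cl2, rt
Reagents that add atoms: selenium dioxide, O=[Se]=O; tert-butyl hydroperoxide, CC(C)(C)OO
Why: SeO2 allylic hydroxylation (ene reaction, then [2,3]-sigmatropic shift of the allylseleninic acid) puts oxygen on an allylic CH2 and returns the alkene to its original place, so the carbinol lies next to a CH(CH2OAc) carbon; the two allylic CH2 groups are equivalent through the C2 axis and the carbinol configuration is irrelevant.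

Step 6
Reactants: 8 (5R,6R)-5,6-bis(acetoxymethyl)cyclohex-2-en-1-ol
Product: 9 (5R,6R)-5,6-bis(acetoxymethyl)cyclohex-2-en-1-one
Conditions: Dess–Martin periodinane, NaHCO3, CH2Cl2, 0 °C → rt
Reagents that add atoms: none
Why: Dess–Martin oxidation of the allylic alcohol under buffered, non-basic conditions that spare the β-acetoxy ketone; the α-centre is already in the favoured trans arrangement.

Step 7
Reactants: 10 methyl acetoacetate
Product: 11 methyl 2-diazo-3-oxobutanoate
Conditions: 4-acetamidobenzenesulfonyl azide, Et3N, MeCN, 0 °C → rt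
Reagents that add atoms: 4-acetamidobenzenesulfonyl azide, CC(=O)Nc1ccc(cc1)S(=O)(=O)N=[N+]=[N-]
Why: Regitz diazo transfer to the activated methylene of a β-keto ester.

Step 8
Reactants: 11 methyl 2-diazo-3-oxobutanoate; 12 benzyl alcohol
Product: 13 methyl 2-benzyloxy-3-oxobutanoate (racemic)
Conditions: Rh2(OAc)4 (1 mol%), 12 (1.5 equiv), CH2Cl2, reflux
Reagents that add atoms: none
Why: rhodium-carbenoid O–H insertion of a 2-diazo-1,3-dicarbonyl compound into an alcohol, which places the future C7 oxygen with its benzyl group.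

Step 9
Reactants: 13 methyl 2-benzyloxy-3-oxobutanoate
Product: 15 methyl 2-benzyloxy-3-methoxybut-2-enoate (E/Z mixture), via sodium enolate 14 (not isolated)
Conditions: NaH, THF–DMPU, 0 °C; Me2SO4, 0 °C → rt
Reagents that add atoms: dimethyl sulfate, COS(=O)(=O)OC
Why: O-alkylation of a β-keto ester enolate, favoured by the hard electrophile, the dipolar aprotic co-solvent and the fully substituted α-carbon; the alkene geometry is of no consequence.

Step 10
Reactants: 15 methyl 2-benzyloxy-3-methoxybut-2-enoate
Product: 17 2-benzyloxy-1,3-dimethoxy-1-(trimethylsilyloxy)buta-1,3-diene, via lithium dienolate 16 (not isolated)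
Conditions: LiN(i-Pr)2 (LDA), THF, −78 °C; Me3SiCl, −78 °C → rt; non-aqueous work-up
Reagents that add atoms: chlorotrimethylsilane, C[Si](C)(C)Cl
Why: γ-deprotonation of the β-methoxy crotonate and O-silylation of the dienolate, the standard preparation of 1-alkoxy-1-silyloxy (Brassard-type) dienes; the ketene-acetal geometry does not matter.

Step 11
Reactants: 9 (5R,6R)-5,6-bis(acetoxymethyl)cyclohex-2-en-1-one; 17 2-benzyloxy-1,3-dimethoxy-1-(trimethylsilyloxy)buta-1,3-diene
Product: 20 (2R,3R)-2,3-bis(acetoxymethyl)-7-benzyloxy-8-hydroxy-6-methoxy-3,4-dihydronaphthalen-1(2H)-one, via silyl ketal cycloadduct 18 (not isolated), via dihydro enol 19 (not isolated)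
Conditions: 17 (1.8 equiv), HNTf2 (10 mol%), CH2Cl2, −78 → −30 °C; 0.1 M HCl, THF, 0 °C (brief); DDQ (1.1 equiv), PhH, rt
Reagents that add atoms: none
Why: Me3SiNTf2, formed in the flask from HNTf2 and a little 17, silylates the enone carbonyl; the nucleophilic CH2 terminus of 17 adds to the enone β-carbon (vinylogous Mukaiyama–Michael, C5–C4a) and the resulting C1–C8a silyl enol ether closes on the silyloxy(methoxy)carbenium carbon (C8–C8a), a stepwise Lewis-acid-catalysed Diels–Alder reaction. Ring A thus closes as a six-membered carbocycle in a 6-(enolexo)-exo-trig mode, the closest known reaction type being the acid-catalysed [4+2] addition of silyloxy and ketene-acetal dienes to cycloalkenones followed by aromatisation (Brassard–Danishefsky benzannulation). Dilute acid collapses the mixed silyl ketal of 18 (loss of methanol and trimethylsilanol) to the enolised 1,8-dione 19, and DDQ removes hydride from C4a/C5 and then a proton to give the arene, whose C8 hydroxyl is chelated to the C1 ketone. No new stereocentre survives (C4a and C8a become sp2) and C2 and C3 are not touched; C2, although α to the ketone, already carries its substituent trans to that on C3, so enolisation would return the same isomer. The selectivity needed is regiochemical (C5 to C4a, C8 to C8a) and is secured by the matched polarisation of the ketene-acetal diene and the enone, so that C6 OMe, C7 OBn and C8 OH arrive already distinguished.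

Step 12
Reactants: 20 (2R,3R)-2,3-bis(acetoxymethyl)-7-benzyloxy-8-hydroxy-6-methoxy-3,4-dihydronaphthalen-1(2H)-one
Product: 21 (2R,3R)-2,3-bis(acetoxymethyl)-7-benzyloxy-6,8-dimethoxy-3,4-dihydronaphthalen-1(2H)-one
Conditions: MeI (excess), Ag2O, DMF, rt, dark
Reagents that add atoms: iodomethane, CI
Why: Purdie-type methylation, the classical way to methylate a chelated peri-hydroxyl in a base-sensitive substrate, chosen so that the β-acetoxy ketone is not enolised and does not lose acetate by E1cB elimination.

Step 13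
Reactants: 21 (2R,3R)-2,3-bis(acetoxymethyl)-7-benzyloxy-6,8-dimethoxy-3,4-dihydronaphthalen-1(2H)-one
Product: 22 (2R,3R)-2,3-bis(acetoxymethyl)-7-benzyloxy-6,8-dimethoxy-1,2,3,4-tetrahydronaphthalen-1-ol (C1 epimers)
Conditions: NaBH4, CeCl3·7H2O, MeOH–THF, −20 → 0 °C
Reagents that add atoms: none
Why: Luche-type borohydride reduction of the aryl ketone at low temperature, which leaves the acetates intact; the carbinol configuration is irrelevant because C1 is ionised in the next step.

Step 14
Reactants: 22 (2R,3R)-2,3-bis(acetoxymethyl)-7-benzyloxy-6,8-dimethoxy-1,2,3,4-tetrahydronaphthalen-1-ol; 23 2,6-dimethoxyphenol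
Product: 24 (1S,2R,3R)-2,3-bis(acetoxymethyl)-7-benzyloxy-1-(4-hydroxy-3,5-dimethoxyphenyl)-6,8-dimethoxy-1,2,3,4-tetrahydronaphthalene
Conditions: 23 (4 equiv), Bi(OTf)3 (10 mol%), CH2Cl2–MeNO2, −20 → 0 °C
Reagents that add atoms: none
Why: SN1 Friedel–Crafts benzylation in which the C1 cation (stabilised by the C8 and C6 methoxy groups) is attacked by the phenol at its carbon para to OH; the new C1 centre is set by attack on the face opposite the C2 acetoxymethyl group, reinforced by transient participation of that acetate carbonyl on the syn face (six-membered dioxanylium), giving the 1,2-trans (1S) isomer as in related arylations of 2,3-disubstituted tetralin cations.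

Step 15
Reactants: 24 (1S,2R,3R)-2,3-bis(acetoxymethyl)-7-benzyloxy-1-(4-hydroxy-3,5-dimethoxyphenyl)-6,8-dimethoxy-1,2,3,4-tetrahydronaphthalene
Product: 25 (1S,2R,3R)-7-benzyloxy-1-(4-hydroxy-3,5-dimethoxyphenyl)-6,8-dimethoxy-1,2,3,4-tetrahydronaphthalene-2,3-dimethanol
Conditions: K2CO3 (cat.), MeOH, rt, argon
Reagents that add atoms: none
Why: base-catalysed transesterification of the two primary acetates to methyl acetate, run under argon to protect the electron-rich phenolate; no stereocentre is epimerisable.

Step 16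
Reactants: 25 (1S,2R,3R)-7-benzyloxy-1-(4-hydroxy-3,5-dimethoxyphenyl)-6,8-dimethoxy-1,2,3,4-tetrahydronaphthalene-2,3-dimethanol
Product: 26 (1S,2R,3R)-7-hydroxy-1-(4-hydroxy-3,5-dimethoxyphenyl)-6,8-dimethoxy-1,2,3,4-tetrahydronaphthalene-2,3-dimethanol (target CNP0153696.1)
Conditions: H2 (1 atm), palladium on carbon (Pd/C, 10%), MeOH–EtOAc, rt
Reagents that add atoms: none
Why: hydrogenolysis of the aryl benzyl ether frees the C7 hydroxyl under neutral conditions that leave the methyl ethers, the alcohols and the three stereocentres untouched.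

**Compound list**

1 | fumaric acid | OC(=O)/C=C/C(=O)O | starting material
2 | (1S,2R,5S)-menthol | CC(C)[C@H]1CC[C@H](C)C[C@@H]1O | starting material
3 | di[(1S,2R,5S)-menthyl] fumarate | CC(C)[C@H]1CC[C@H](C)C[C@@H]1OC(=O)/C=C/C(=O)O[C@H]1C[C@@H](C)CC[C@@H]1C(C)C | intermediate
4 | buta-1,3-diene | C=CC=C | starting material
5 | di[(1S,2R,5S)-menthyl] (1R,2R)-cyclohex-4-ene-1,2-dicarboxylate | CC(C)[C@H]1CC[C@H](C)C[C@@H]1OC(=O)[C@@H]1CC=CC[C@H]1C(=O)O[C@H]1C[C@@H](C)CC[C@@H]1C(C)C | intermediate
6 | (1R,2R)-cyclohex-4-ene-1,2-dimethanol | OC[C@@H]1CC=CC[C@H]1CO | intermediate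
7 | (4R,5R)-4,5-bis(acetoxymethyl)cyclohexene | CC(=O)OC[C@@H]1CC=CC[C@H]1COC(C)=O | intermediate
8 | (5R,6R)-5,6-bis(acetoxymethyl)cyclohex-2-en-1-ol (C1 epimers) | OC1C=CC[C@@H](COC(C)=O)[C@@H]1COC(C)=O | intermediate
9 | (5R,6R)-5,6-bis(acetoxymethyl)cyclohex-2-en-1-one | O=C1C=CC[C@@H](COC(C)=O)[C@@H]1COC(C)=O | intermediate
10 | methyl acetoacetate | COC(=O)CC(C)=O | starting material
11 | methyl 2-diazo-3-oxobutanoate | COC(=O)C(=[N+]=[N-])C(C)=O | intermediate
12 | benzyl alcohol | OCc1ccccc1 | starting material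
13 | methyl 2-benzyloxy-3-oxobutanoate (racemic) | COC(=O)C(OCc1ccccc1)C(C)=O | intermediate
14 | sodium enolate of 13 (not isolated) | [Na+].COC(=O)C(OCc1ccccc1)=C(C)[O-] | intermediate
15 | methyl 2-benzyloxy-3-methoxybut-2-enoate (E/Z mixture) | COC(=O)C(OCc1ccccc1)=C(C)OC | intermediate
16 | lithium dienolate of 15 (not isolated) | [Li+].C=C(OC)C(OCc1ccccc1)=C(OC)[O-] | intermediate
17 | 2-benzyloxy-1,3-dimethoxy-1-(trimethylsilyloxy)buta-1,3-diene (drawn as one ketene-acetal isomer; either serves) | C=C(OC)/C(OCc1ccccc1)=C(\OC)O[Si](C)(C)C | intermediate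
18 | (2R,3R)-2,3-bis(acetoxymethyl)-7-benzyloxy-6,8-dimethoxy-8-(trimethylsilyloxy)-3,4,4a,5,8,8a-hexahydronaphthalen-1(2H)-one, silyl ketal cycloadduct (not isolated) | O=C1C2C(OC)(O[Si](C)(C)C)C(OCc3ccccc3)=C(OC)CC2C[C@@H](COC(C)=O)[C@@H]1COC(C)=O | intermediate
19 | (2R,3R)-2,3-bis(acetoxymethyl)-7-benzyloxy-8-hydroxy-6-methoxy-3,4,4a,5-tetrahydronaphthalen-1(2H)-one, enol of the 1,8-dione (not isolated) | O=C1C2=C(O)C(OCc3ccccc3)=C(OC)CC2C[C@@H](COC(C)=O)[C@@H]1COC(C)=O | intermediate
20 | (2R,3R)-2,3-bis(acetoxymethyl)-7-benzyloxy-8-hydroxy-6-methoxy-3,4-dihydronaphthalen-1(2H)-one | O=C1c2c(cc(OC)c(OCc3ccccc3)c2O)C[C@@H](COC(C)=O)[C@@H]1COC(C)=O | intermediate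
21 | (2R,3R)-2,3-bis(acetoxymethyl)-7-benzyloxy-6,8-dimethoxy-3,4-dihydronaphthalen-1(2H)-one | O=C1c2c(cc(OC)c(OCc3ccccc3)c2OC)C[C@@H](COC(C)=O)[C@@H]1COC(C)=O | intermediate
22 | (2R,3R)-2,3-bis(acetoxymethyl)-7-benzyloxy-6,8-dimethoxy-1,2,3,4-tetrahydronaphthalen-1-ol (C1 epimers) | OC1c2c(cc(OC)c(OCc3ccccc3)c2OC)C[C@@H](COC(C)=O)[C@@H]1COC(C)=O | intermediate
23 | 2,6-dimethoxyphenol | COc1cccc(OC)c1O | starting material
24 | (1S,2R,3R)-2,3-bis(acetoxymethyl)-7-benzyloxy-1-(4-hydroxy-3,5-dimethoxyphenyl)-6,8-dimethoxy-1,2,3,4-tetrahydronaphthalene | COc1cc([C@H]2c3c(cc(OC)c(OCc4ccccc4)c3OC)C[C@@H](COC(C)=O)[C@@H]2COC(C)=O)cc(OC)c1O | intermediate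
25 | (1S,2R,3R)-7-benzyloxy-1-(4-hydroxy-3,5-dimethoxyphenyl)-6,8-dimethoxy-1,2,3,4-tetrahydronaphthalene-2,3-dimethanol | COc1cc([C@H]2c3c(cc(OC)c(OCc4ccccc4)c3OC)C[C@@H](CO)[C@@H]2CO)cc(OC)c1O | intermediate
26 | (1S,2R,3R)-7-hydroxy-1-(4-hydroxy-3,5-dimethoxyphenyl)-6,8-dimethoxy-1,2,3,4-tetrahydronaphthalene-2,3-dimethanol | COc1cc([C@H]2c3c(cc(OC)c(O)c3OC)C[C@@H](CO)[C@@H]2CO)cc(OC)c1O | target

**Count**

Total steps: 16. Longest linear sequence: 12 steps (steps 1–6, then 11–16); the diene branch (steps 7–10) joins at step 11.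

**Steps most likely to fail, with fallbacks**

1. Step 11 (ring A benzannulation). After the first C–C bond is made, the silyl group may leave the carboxonium ion faster than the ring closes, so that the sequence stops at the open conjugate adduct; the acid may also simply protodesilylate the diene. The fallback activates the dienophile instead, so that a concerted thermal cycloaddition becomes possible and the leaving group for aromatisation is carried in the substrate. It sets out from enone 9. Br2 in CH2Cl2 at 0 °C should give the (5R,6R)-2,3-dibromo-5,6-bis(acetoxymethyl)cyclohexan-1-one F1, from which Et3N removes HBr in the same flask to give the (5R,6R)-2-bromo-5,6-bis(acetoxymethyl)cyclohex-2-en-1-one F2, a cyclohexynone equivalent and a better dienophile. Heating F2 with diene 17 in toluene without acid should give the 8a-bromo silyl ketal cycloadduct F3 in the same orientation. Dilute acid then gives the 8a-bromo-1,8-dione F4, and DBU removes HBr across C8a–C4a; tautomerisation gives tetralone 20 without an oxidant, where the route is rejoined.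

2. Step 14 (C1 arylation). The long-lived, doubly methoxy-stabilised C1 cation may lose the C2 proton and scramble C2 on re-protonation, may be captured at the phenol oxygen or at the carbon next to a methoxy group, or may be attacked with too little facial preference. The fallback replaces the Friedel–Crafts reaction on the free phenol by ipso-substitution of an aryl–boron bond, which fixes the site and masks the phenol. It sets out from alcohol 22. Commercial (4-benzyloxy-3,5-dimethoxyphenyl)boronic acid F5 is converted with KHF2 into potassium (4-benzyloxy-3,5-dimethoxyphenyl)trifluoroborate F6. F6 with 22 and BF3·OEt2 in MeCN–CH2Cl2 at 0 °C should give the (1S,2R,3R)-1-(4-benzyloxy-3,5-dimethoxyphenyl) diacetate F7; the bulkier borate nucleophile should also favour the face away from the C2 substituent. K2CO3 in MeOH gives the corresponding 2,3-dimethanol F8, and hydrogenolysis of both benzyl ethers (H2, Pd/C) gives target 26, where the route is rejoined.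

3. Step 5 (allylic hydroxylation). The ene reaction of the unactivated disubstituted alkene may be slow or incomplete, with over-oxidation or radical pathways that place oxygen on the transposed position. The fallback brings the allylic oxygen in with the diene. It sets out from fumarate 3. Compound 3 and commercial (E)-1-acetoxybuta-1,3-diene F9 with Et2AlCl (or thermally, with recrystallisation) should give the dimenthyl trans-3-acetoxycyclohex-4-ene-1,2-dicarboxylate F10, with the same sense at the two ester-bearing carbons as in diester 5; the extra carbinol centre is irrelevant. LiAlH4 gives (5R,6R)-5,6-bis(hydroxymethyl)cyclohex-2-en-1-ol F11. MnO2 oxidises only the allylic secondary alcohol to (5R,6R)-5,6-bis(hydroxymethyl)cyclohex-2-en-1-one F12, and Ac2O in pyridine gives enone 9, where the route is rejoined.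

**Further compounds**

F1 | step 11 | (5R,6R)-2,3-dibromo-5,6-bis(acetoxymethyl)cyclohexan-1-one | O=C1C(Br)C(Br)C[C@@H](COC(C)=O)[C@@H]1COC(C)=O
F2 | step 11 | (5R,6R)-2-bromo-5,6-bis(acetoxymethyl)cyclohex-2-en-1-one | O=C1C(Br)=CC[C@@H](COC(C)=O)[C@@H]1COC(C)=O
F3 | step 11 | 8a-bromo silyl ketal cycloadduct (8a-bromo analogue of 18) | O=C1C2(Br)C(OC)(O[Si](C)(C)C)C(OCc3ccccc3)=C(OC)CC2C[C@@H](COC(C)=O)[C@@H]1COC(C)=O
F4 | step 11 | (2R,3R)-2,3-bis(acetoxymethyl)-7-benzyloxy-8a-bromo-6-methoxy-2,3,4,4a,5,8a-hexahydronaphthalene-1,8-dione | O=C1C2(Br)C(=O)C(OCc3ccccc3)=C(OC)CC2C[C@@H](COC(C)=O)[C@@H]1COC(C)=O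
F5 | step 14 | (4-benzyloxy-3,5-dimethoxyphenyl)boronic acid (purchased) | OB(O)c1cc(OC)c(OCc2ccccc2)c(OC)c1
F6 | step 14 | potassium (4-benzyloxy-3,5-dimethoxyphenyl)trifluoroborate | [K+].F[B-](F)(F)c1cc(OC)c(OCc2ccccc2)c(OC)c1
F7 | step 14 | (1S,2R,3R)-2,3-bis(acetoxymethyl)-7-benzyloxy-1-(4-benzyloxy-3,5-dimethoxyphenyl)-6,8-dimethoxy-1,2,3,4-tetrahydronaphthalene | COc1cc([C@H]2c3c(cc(OC)c(OCc4ccccc4)c3OC)C[C@@H](COC(C)=O)[C@@H]2COC(C)=O)cc(OC)c1OCc1ccccc1
F8 | step 14 | (1S,2R,3R)-7-benzyloxy-1-(4-benzyloxy-3,5-dimethoxyphenyl)-6,8-dimethoxy-1,2,3,4-tetrahydronaphthalene-2,3-dimethanol | COc1cc([C@H]2c3c(cc(OC)c(OCc4ccccc4)c3OC)C[C@@H](CO)[C@@H]2CO)cc(OC)c1OCc1ccccc1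
F9 | step 5 | (E)-1-acetoxybuta-1,3-diene (purchased) | CC(=O)O/C=C/C=C
F10 | step 5 | di[(1S,2R,5S)-menthyl] trans-3-acetoxycyclohex-4-ene-1,2-dicarboxylate (3-acetoxy analogue of 5; C3 epimers) | CC(=O)OC1C=CC[C@@H](C(=O)O[C@H]2C[C@@H](C)CC[C@@H]2C(C)C)[C@@H]1C(=O)O[C@H]1C[C@@H](C)CC[C@@H]1C(C)C
F11 | step 5 | (5R,6R)-5,6-bis(hydroxymethyl)cyclohex-2-en-1-ol (C1 epimers) | OC1C=CC[C@@H](CO)[C@@H]1CO
F12 | step 5 | (5R,6R)-5,6-bis(hydroxymethyl)cyclohex-2-en-1-one | O=C1C=CC[C@@H](CO)[C@@H]1CO
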